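## Analysis of the target

Target 39 is a trans-fused clerodane decalin. Ring A (C1–C5, C10) carries the 1α-acetate and the C4 exocyclic methylene (C18); ring B (C5–C10) carries the 6β-acetate, the 7α-isobutyrate, the free tertiary 8α-alcohol with the C17 methyl, and the quaternary C9 with the C20 methyl and the side chain. The side chain is C11 (R, acetate), C12 and a β-substituted butenolide (C13–C16). There are eight stereocentres. C5 and C9 are quaternary and their methyl groups (C19, C20) are syn-diaxial on the β-face; H10 is axial on the α-face; all three secondary ring oxygens are equatorial, and the C8 hydroxyl is axial. The sensitive groups are four esters of two kinds on neighbouring oxygens next to a free tertiary alcohol, the base-labile butenolide, and the methylene, which rules out general alkene oxidants once it is present. The hardest points are the C5–C10–C9–C8 array, the telling apart of the C7 oxygen from C1, C6 and C11, and the axial hydrogen at C7, which lies between the two axial methyl groups and cannot be delivered there by a hydride reagent. The strategy rests on C5 being the branch point of three chains (C4 to C1, C6 to C8, C10 to C9), and on the C1 oxygen, H10 and the C9 substituents corresponding to anti addition of C1 and C8 across an (E)-C9=C10 alkene.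

## Retrosynthetic reasoning

**Butenolide.** The C13=C14 bond of 39 is cut last, which leads to diene ester 38. Ring-closing metathesis forms the lactone without base and does not touch the hindered C4 methylene. The acetate at C11 is put on just before (37 to 38).

**C11–C12.** Alcohol 37 is cut to aldehyde 33 and the 2-substituted allylsilane 36 (made from 34 and 35). C11 is the only stereocentre outside the decalin. The free 8α-hydroxyl sits 1,3 to the aldehyde, so a chelating aluminium Lewis acid should lock the carbonyl group and leave open only the face away from ring A. The nucleophile already holds C13, C16 and the acrylate, so no ozonolysis or furan oxidation is needed later.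

**Acyl pattern.** Aldehyde 33 goes back through 32 and 31 to mono-isobutyrate 30 and tetraol 28. In 28 the C6–C8 triol has the equatorial, equatorial, axial pattern in which a stannylene acetal activates the middle oxygen. The isobutyrate can therefore be placed on O7 alone, and C1 and C6 are acetylated together.

**Ring B oxygens.** Tetraol 28 is traced to hydroxy dione 26, and this through dione 24 and ketol 23 to ketone 21. Two simpler ideas were dropped here.
- Hydroxylation of C8 through the more substituted enolate of 21 is not regioselective enough. C6 is therefore raised to the ketone level first, so that C8 is the only enolizable position.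
- A hydride would attack the C7 carbonyl from the α-face and give the axial 7β-alcohol. The dione is therefore reduced by a dissolving metal, which gives the equatorial alcohol at C6 and at C7.

The C11 silyl ether is triisopropylsilyl so that it survives this reduction.

**Key disconnection.** Ketone 21 is cut at C1–C10 and C8–C9 to aldehyde 20. One Lewis-acid step would close both rings and set C1, C10, C9 and C8 from the single centre C5. The C4 methylene is already in place, and the ketone ends up between C6 and C8, the two carbons still to be oxygenated.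

**Functional groups of 20.** The aldehyde has to be released last and without acid or fluoride, because of the enol silane. It is therefore traced through alcohol 19 to hydroxy ketone 16, and 16 through 15, 14 and 13 to keto enoate 12. The (E)-C9=C10 bond comes from a Wittig reaction of aldehyde 10 with ylide 11.

**C7 ketone.** Keto aldehyde 10 is the reduction product of enol lactone 9, which is the cycloisomer of alkynoic acid 8. The butynyl group is a masked 2-oxobutyl group, and the C10 carboxyl fixes the position of the new oxygen at C7.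

**C5.** Acid 8 is cut at C5–C6 to acid 5 and bromide 6. Alkylation of the dienediolate of 5 forms the quaternary centre with the methylene already in place. The two carboxylate oxygens are equivalent, so there is no enolate geometry to control, and a chiral lithium amide in the aggregate sets the configuration.

**Acid 5.** It comes from ester 4, the product of copper-catalysed addition of the Grignard reagent of 1 to allenoate 2. This gives the β,γ-unsaturated ester with the double bond fixed as the C4 methylene.

## Alternatives that were turned down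

**Alternative 1:** ring B is cut at C5–C6. In the forward step a cyclopropanol that holds C8, C7 and C6 is oxidised by one electron with Mn(acac)3. The ring opens to the C8 ketone and a primary C6 radical, which adds to the β-carbon C5 of a ring A enone and gives dione A1.
- For: the key step is of a known type and creates the C5 quaternary centre. The C8 ketone of A1 would take up the C17 methyl and the tertiary alcohol in one addition. On precedent for the key step this alternative is stronger than the chosen one.
- Against: in A1 C6 and C7 are bare methylenes and C6 has no neighbouring activating group. C4 is a ketal that must later be methylenated next to a quaternary carbon. C11 is a nitrile that has to be reduced. The C9 quaternary centre and the absolute configuration have to be set before the key step by other means.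
- Comparison: the chosen route gets four stereocentres and both rings from one centre and leaves a carbonyl between C6 and C8. A1 would need more redox steps on ring B than the chosen route needs in total for it.

**Alternative 2:** C9–C11 and C8–O are cut. In the forward step the magnesium alkoxide of a C7 allylic alcohol directs a furyl-substituted nitrile oxide onto a tetrasubstituted C8=C9 alkene and gives isoxazoline A2.
- For: C9, the C8 oxygen and the whole side-chain skeleton arrive in one suprafacial step, cis to the C7 oxygen as the target requires, and C11 is latent in the C=N bond. On convergence of the side chain and on the C7/C8 relationship this alternative is stronger than the chosen route.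
- Against: the substrate must already be a complete decalin with C5, C1, C6 and C7 set, so the ring construction and the 6,7-trans-diol are left unsolved. A tetrasubstituted alkene next to C10 and under the C19 methyl is a poor dipolarophile. C4 is again a ketal, the furan must be oxidised to the butenolide at the end, and C11 still needs a stereoselective reduction after N–O cleavage.
- Comparison: the chosen route appends the side chain in three steps from an aldehyde, so the advantage of A2 there is small against the length of the route to its substrate.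

**Alternative 3:** ring B is cut at C7–C8. In the forward step divalent samarium (SmI2) reduces a C7 aldehyde to its ketyl, which adds to a C8 methyl ketone and gives cis-diol A3.
- For: A3 has the C7 secondary and C8 tertiary hydroxyls cis and already told apart, with the methylene in place. This is the point at which the chosen route needs a dissolving-metal reduction and a tin-directed acylation, so this alternative is stronger there.
- Against: the substrate is a single ring A that must already carry the C5 and C9 quaternary centres on either side of C10, the C6 oxygen and two side arms in the right relative configuration. That array is the real problem of the target and is not addressed. The facial course of the coupling depends on the conformation of two flexible arms.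
- Comparison: the chosen route solves the carbon skeleton in one step and accepts more work on ring B afterwards.

Key step: step 13

## Remarks before the steps

Remark on conventions: clerodane numbering is used throughout (C18 = methylene on C4; C19, C17, C20 = methyls on C5, C8, C9; C11–C16 = side chain); α and β refer to the decalin with the C19 methyl β.

Remark on step 3: the sense of induction of the tetramine with this dienediolate is assumed to give (R)-8 with the (S,S)-base; if it is the opposite, the antipodal base is used and nothing else changes.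

## Steps

Step 1
Reactants: 1 (3-bromopropoxy)(tert-butyl)dimethylsilane; 2 ethyl 2-methylbuta-2,3-dienoate
Product: 4 ethyl (±)-6-[(tert-butyldimethylsilyl)oxy]-2-methyl-3-methylidenehexanoate, via 3-(tert-butyldimethylsilyloxy)propylmagnesium bromide 3 (not isolated)
Conditions: Mg, THF; CuBr·SMe2 (10 mol%), THF, −78 °C, then 2; AcOH, −78 °C
Reagents that add atoms: none
Why: Copper-catalysed conjugate addition of a Grignard reagent to a 2,3-dienoate places the alkyl group on the central allene carbon, and kinetic α-protonation of the dienolate should give the β,γ-unsaturated ester, so the C4 methylene is formed without regiochemical doubt.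

Step 2
Reactants: 4 ethyl (±)-6-[(tert-butyldimethylsilyl)oxy]-2-methyl-3-methylidenehexanoate
Product: 5 (±)-6-[(tert-butyldimethylsilyl)oxy]-2-methyl-3-methylidenehexanoic acid
Conditions: LiOH, THF/MeOH/H2O, rt; aq. HCl to pH 4, 0 °C
Reagents that add atoms: lithium hydroxide, [Li+].[OH-]
Why: Saponification of an unhindered ester; the primary silyl ether should survive the cold, mildly acidic work-up.

Step 3
Reactants: 5 (±)-6-[(tert-butyldimethylsilyl)oxy]-2-methyl-3-methylidenehexanoic acid; 6 1-bromobut-2-yne
Product: 8 (2R)-2-(but-2-yn-1-yl)-6-[(tert-butyldimethylsilyl)oxy]-2-methyl-3-methylidenehexanoic acid, via dilithium dienediolate 7 (not isolated)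
Conditions: (S,S)-N,N′-bis(1-phenyl-2-(piperidin-1-yl)ethyl)propane-1,3-diamine (1.05 equiv), n-BuLi (4.0 equiv), THF, 0 °C; 6, −78 °C; aq. HCl (amine recovered)
Reagents that add atoms: none
Why: Enantioselective α-alkylation of a carboxylic acid dienediolate held in a mixed aggregate with a chiral dilithium amide, which acts as a non-covalent auxiliary. The two oxygens of the dienediolate are equivalent, so no enolate geometry has to be controlled, and the reactive propargylic bromide should alkylate at the α-carbon to create the quaternary C5 (R) with the methylene deconjugated.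

Step 4
Reactants: 8 (2R)-2-(but-2-yn-1-yl)-6-[(tert-butyldimethylsilyl)oxy]-2-methyl-3-methylidenehexanoic acid
Product: 9 (3R,5Z)-3-{5-[(tert-butyldimethylsilyl)oxy]pent-1-en-2-yl}-5-ethylidene-3-methyloxolan-2-one
Conditions: PdCl2(PhCN)2 (5 mol%), Et3N (10 mol%), THF, rt
Reagents that add atoms: none
Why: Cycloisomerization of a 4-alkynoic acid by divalent palladium: 5-exo-dig anti-oxypalladation and protodemetalation give the (Z)-enol lactone, so the carboxyl group puts the new oxygen on C7 and not on C8.

Step 5
Reactants: 9 (3R,5Z)-3-{5-[(tert-butyldimethylsilyl)oxy]pent-1-en-2-yl}-5-ethylidene-3-methyloxolan-2-one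
Product: 10 (2R)-2-{5-[(tert-butyldimethylsilyl)oxy]pent-1-en-2-yl}-2-methyl-4-oxohexanal
Conditions: i-Bu2AlH (1.1 equiv), CH2Cl2, −78 °C; MeOH, aq. sodium potassium tartrate
Reagents that add atoms: none
Why: Partial reduction of a lactone: the aluminium hemiacetal should hold at −78 °C and fall apart on work-up to the C10 aldehyde and, through the enol, the C7 ketone; C5 has no hydrogen and cannot epimerize.

Step 6
Reactants: 10 (2R)-2-{5-[(tert-butyldimethylsilyl)oxy]pent-1-en-2-yl}-2-methyl-4-oxohexanal; 11 ethyl 2-(triphenyl-λ5-phosphanylidene)propanoate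
Product: 12 ethyl (2E,4S)-8-[(tert-butyldimethylsilyl)oxy]-2,4-dimethyl-5-methylidene-4-(2-oxobutyl)oct-2-enoate
Conditions: toluene, 90 °C
Reagents that add atoms: none
Why: Wittig reaction of a stabilized ylide, which reacts with the aldehyde and not with the ketone and gives the (E)-trisubstituted enoate (C5 and C20 cis), the geometry that the key step translates into the C9 configuration.

Step 7
Reactants: 12 ethyl (2E,4S)-8-[(tert-butyldimethylsilyl)oxy]-2,4-dimethyl-5-methylidene-4-(2-oxobutyl)oct-2-enoate
Product: 13 (2E,4S)-8-[(tert-butyldimethylsilyl)oxy]-4-(2-hydroxybutyl)-2,4-dimethyl-5-methylideneoct-2-en-1-ol (both epimers at the C7 carbinol)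
Conditions: i-Bu2AlH (4 equiv), CH2Cl2, −78 → 0 °C; aq. sodium potassium tartrate
Reagents that add atoms: none
Why: 1,2-Reduction of the enoate to the allylic alcohol; the ketone is reduced as well, which is accepted because the carbinol is re-oxidized in step 9 and its configuration is of no consequence.

Step 8
Reactants: 13 (2E,4S)-8-[(tert-butyldimethylsilyl)oxy]-4-(2-hydroxybutyl)-2,4-dimethyl-5-methylideneoct-2-en-1-ol
Product: 14 (5S,6E)-1-[(tert-butyldimethylsilyl)oxy]-5-(2-hydroxybutyl)-5,7-dimethyl-4-methylidene-8-[(triisopropylsilyl)oxy]oct-6-ene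
Conditions: TIPSCl (1.05 equiv), imidazole, DMF, 0 °C
Reagents that add atoms: chlorotriisopropylsilane, CC(C)[Si](Cl)(C(C)C)C(C)C
Why: Silylation with a bulky chlorosilane is selective for the primary allylic hydroxyl over the secondary one; the triisopropylsilyl ether is chosen because it has no aryl group and will survive step 17.

Step 9
Reactants: 14 (5S,6E)-1-[(tert-butyldimethylsilyl)oxy]-5-(2-hydroxybutyl)-5,7-dimethyl-4-methylidene-8-[(triisopropylsilyl)oxy]oct-6-ene
Product: 15 (5S,6E)-1-[(tert-butyldimethylsilyl)oxy]-5,7-dimethyl-4-methylidene-5-(2-oxobutyl)-8-[(triisopropylsilyl)oxy]oct-6-ene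
Conditions: Dess–Martin periodinane, CH2Cl2, rt
Reagents that add atoms: none
Why: Dess–Martin oxidation of the secondary alcohol restores the C7 ketone; the silyl ethers and alkenes are inert.

Step 10
Reactants: 15 (5S,6E)-1-[(tert-butyldimethylsilyl)oxy]-5,7-dimethyl-4-methylidene-5-(2-oxobutyl)-8-[(triisopropylsilyl)oxy]oct-6-ene
Product: 16 (5S,6E)-5,7-dimethyl-4-methylidene-5-(2-oxobutyl)-8-[(triisopropylsilyl)oxy]oct-6-en-1-ol
Conditions: PPTS (10 mol%), MeOH, rt
Reagents that add atoms: none
Why: Acid-catalysed methanolysis removes a primary tert-butyldimethylsilyl ether much faster than a triisopropylsilyl ether, which frees the C1 hydroxyl only.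

Step 11
Reactants: 16 (5S,6E)-5,7-dimethyl-4-methylidene-5-(2-oxobutyl)-8-[(triisopropylsilyl)oxy]oct-6-en-1-ol
Product: 19 (5S,6E)-5-{(2Z)-2-[(tert-butyldimethylsilyl)oxy]but-2-en-1-yl}-5,7-dimethyl-4-methylidene-8-[(triisopropylsilyl)oxy]oct-6-en-1-ol, via trimethylsilyl ether 17 (not isolated), via bis-silyl compound 18 (not isolated)
Conditions: TMSCl, Et3N, CH2Cl2, 0 °C; TBSOTf, Et3N, −78 → 0 °C; then K2CO3, MeOH, 0 °C
Reagents that add atoms: tert-butyldimethylsilyl trifluoromethanesulfonate, CC(C)(C)[Si](C)(C)OS(=O)(=O)C(F)(F)F
Why: The hydroxyl is masked for the moment as its trimethylsilyl ether. Soft enolization with the silyl triflate and amine takes place on the ethyl side (C8), since the C6 methylene is neopentyl, and should give mainly the (Z)-enol ether. Basic methanol then removes the primary trimethylsilyl ether and leaves the tert-butyldimethylsilyl enol ether.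

Step 12
Reactants: 19 (5S,6E)-5-{(2Z)-2-[(tert-butyldimethylsilyl)oxy]but-2-en-1-yl}-5,7-dimethyl-4-methylidene-8-[(triisopropylsilyl)oxy]oct-6-en-1-ol
Product: 20 (5S,6E)-5-{(2Z)-2-[(tert-butyldimethylsilyl)oxy]but-2-en-1-yl}-5,7-dimethyl-4-methylidene-8-[(triisopropylsilyl)oxy]oct-6-enal
Conditions: Dess–Martin periodinane, pyridine, CH2Cl2, 0 °C
Reagents that add atoms: none
Why: Buffered Dess–Martin oxidation releases the C1 aldehyde under neutral conditions that the enol silane tolerates; the aldehyde is used at once.

Step 13
Reactants: 20 (5S,6E)-5-{(2Z)-2-[(tert-butyldimethylsilyl)oxy]but-2-en-1-yl}-5,7-dimethyl-4-methylidene-8-[(triisopropylsilyl)oxy]oct-6-enal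
Product: 21 (1α,5β,8β,9β,10α)-1-hydroxy-5,8,9-trimethyl-4-methylidene-9-{[(triisopropylsilyl)oxy]methyl}decalin-7-one (trans-fused; 8α-H, 10α-H)
Conditions: Me2AlCl (2.5 equiv), CH2Cl2 (0.005 M), −78 → −40 °C; aq. NaHCO3
Reagents that add atoms: none
Why: Proposed new method: Me2AlCl binds the C1 aldehyde, C10 of the (E)-trisubstituted alkene adds to it, and the tertiary C9 cation so formed is captured by C8 of the silyl enol ether, after which chloride takes the silyl group from the oxocarbenium ion and leaves the C7 ketone. The closest known reaction types are the Me2AlCl-promoted Prins and carbonyl-ene cyclizations of δ,ε-unsaturated aldehydes and cation–olefin polycyclizations that end on an enol silane; their combination in one aldehyde-initiated bicyclization has not been shown on this substrate class. Ring A closes 6-exo with respect to the alkene through a chair (bond C1–C10), and ring B closes through a second chair in which both carbons of the enol ether lie in the new ring (6-endo, bond C8–C9). C1: the aluminium-bound oxygen sits equatorial in the ring A chair, which gives the 1α-alcohol. C10: antiperiplanar addition across the alkene in a chair–chair array is possible only with the C6 arm equatorial and C19 axial on ring A, so the ring fusion is trans (10α-H) and follows from the single (S) centre at C5. C9 and C8: C1 and C8 add to opposite faces of the (E)-alkene, which puts C20 axial (β) and C11 equatorial, and the (Z)-enol ether places C17 equatorial, a centre that is re-made in step 16 in any case. The step needs the C9=C10 alkene to react before the C4 methylene and before a direct aldol of the enol silane; the six-membered chair, the eight-membered ring that the direct aldol would need, and high dilution should secure this.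

Step 14
Reactants: 21 (1α,5β,8β,9β,10α)-1-hydroxy-5,8,9-trimethyl-4-methylidene-9-{[(triisopropylsilyl)oxy]methyl}decalin-7-one
Product: 23 (1α,5β,8β,9β,10α)-1,6-dihydroxy-5,8,9-trimethyl-4-methylidene-9-{[(triisopropylsilyl)oxy]methyl}decalin-7-one (C6 epimers, 6α expected to prevail), via dipotassium alkoxide enolate 22 (not isolated)
Conditions: KN(SiMe3)2 (2.3 equiv), THF, −78 °C; 2-(phenylsulfonyl)-3-phenyloxaziridine; AcOH
Reagents that add atoms: 2-(phenylsulfonyl)-3-phenyloxaziridine, O=S(=O)(N1OC1c1ccccc1)c1ccccc1
Why: Kinetic deprotonation takes the axial hydrogen of the C6 methylene rather than the tertiary C8 hydrogen, and the enolate is hydroxylated by the N-sulfonyloxaziridine (Davis oxidation), which does not touch the methylene. The C6 configuration does not matter because C6 becomes a carbonyl in step 15.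

Step 15
Reactants: 23 (1α,5β,8β,9β,10α)-1,6-dihydroxy-5,8,9-trimethyl-4-methylidene-9-{[(triisopropylsilyl)oxy]methyl}decalin-7-one
Product: 24 (1α,5β,8β,9β,10α)-1-hydroxy-5,8,9-trimethyl-4-methylidene-9-{[(triisopropylsilyl)oxy]methyl}decalin-6,7-dione (in equilibrium with its C7 enol)
Conditions: Cu(OAc)2 (2.2 equiv), MeOH, 50 °C
Reagents that add atoms: none
Why: Divalent copper oxidizes an α-hydroxy ketone to the 1,2-dione through its enediol and leaves the isolated C1 alcohol alone. With C6 now a carbonyl and C5 quaternary, C8 is the only enolizable position.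

Step 16
Reactants: 24 (1α,5β,8β,9β,10α)-1-hydroxy-5,8,9-trimethyl-4-methylidene-9-{[(triisopropylsilyl)oxy]methyl}decalin-6,7-dione
Product: 26 (1α,5β,8α,9β,10α)-1,8-dihydroxy-5,8,9-trimethyl-4-methylidene-9-{[(triisopropylsilyl)oxy]methyl}decalin-6,7-dione, via dipotassium alkoxide enolate 25 (not isolated)
Conditions: KN(SiMe3)2 (2.2 equiv), THF, −78 °C; 2-(phenylsulfonyl)-3-phenyloxaziridine; AcOH, −78 °C
Reagents that add atoms: 2-(phenylsulfonyl)-3-phenyloxaziridine, O=S(=O)(N1OC1c1ccccc1)c1ccccc1
Why: The enolate of the dione can form only at C8, and the oxaziridine should attack it axially from the α-face, anti to the axial C20 methyl on the neighbouring carbon, which gives the 8α-hydroxyl with C17 equatorial. The cold acidic quench is meant to prevent acyloin-type rearrangement of the product.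

Step 17
Reactants: 26 (1α,5β,8α,9β,10α)-1,8-dihydroxy-5,8,9-trimethyl-4-methylidene-9-{[(triisopropylsilyl)oxy]methyl}decalin-6,7-dione
Product: 28 (1α,5β,6β,7α,8α,9β,10α)-5,8,9-trimethyl-4-methylidene-9-{[(triisopropylsilyl)oxy]methyl}decalin-1,6,7,8-tetraol, via 6β-hydroxy 7-ketone 27 (not isolated)
Conditions: Li (10 equiv), NH3(l)/THF, EtOH (6 equiv), −78 → −33 °C; NH4Cl
Reagents that add atoms: none
Why: Dissolving-metal reduction: the dione is taken to its enediolate, which is protonated axially at C6 from the α-face, and the remaining C7 ketone is then reduced under thermodynamic control to the equatorial 7α-alcohol. This is the outcome known for ketones whose axial face is blocked by two syn-axial methyl groups, where hydrides give the axial alcohol. The α-oxygens are present as alkoxides, which are poor leaving groups, and the isolated methylene and the triisopropylsilyl ether are not reduced.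

Step 18
Reactants: 28 (1α,5β,6β,7α,8α,9β,10α)-5,8,9-trimethyl-4-methylidene-9-{[(triisopropylsilyl)oxy]methyl}decalin-1,6,7,8-tetraol
Product: 30 (1α,5β,6β,7α,8α,9β,10α)-1,6,8-trihydroxy-5,8,9-trimethyl-4-methylidene-9-{[(triisopropylsilyl)oxy]methyl}decalin-7-yl 2-methylpropanoate, via dibutylstannylene acetal 29 (not isolated)
Conditions: Bu2SnO (1.1 equiv), toluene, reflux (−H2O); i-PrCOCl (1.05 equiv), 0 °C
Reagents that add atoms: 2-methylpropanoyl chloride, CC(C)C(Cl)=O
Why: Stannylene-acetal-directed acylation: in a triol with the equatorial, equatorial, axial pattern of C6, C7, C8 the tin acetal activates the equatorial oxygen next to the axial one, which is O7, so the isobutyrate should go to C7 alone. The tertiary C8 and the isolated C1 hydroxyls are not activated.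

Step 19
Reactants: 30 (1α,5β,6β,7α,8α,9β,10α)-1,6,8-trihydroxy-5,8,9-trimethyl-4-methylidene-9-{[(triisopropylsilyl)oxy]methyl}decalin-7-yl 2-methylpropanoate
Product: 31 (1α,5β,6β,7α,8α,9β,10α)-1,6-diacetoxy-8-hydroxy-5,8,9-trimethyl-4-methylidene-9-{[(triisopropylsilyl)oxy]methyl}decalin-7-yl 2-methylpropanoate
Conditions: Ac2O, pyridine, DMAP (cat.), CH2Cl2, rt
Reagents that add atoms: acetic anhydride, CC(=O)OC(C)=O
Why: Acetylation of the two secondary hydroxyls; the axial tertiary C8 hydroxyl next to the quaternary C9 should not react under these conditions.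

Step 20
Reactants: 31 (1α,5β,6β,7α,8α,9β,10α)-1,6-diacetoxy-8-hydroxy-5,8,9-trimethyl-4-methylidene-9-{[(triisopropylsilyl)oxy]methyl}decalin-7-yl 2-methylpropanoate
Product: 32 (1α,5β,6β,7α,8α,9β,10α)-1,6-diacetoxy-8-hydroxy-9-(hydroxymethyl)-5,8,9-trimethyl-4-methylidenedecalin-7-yl 2-methylpropanoate
Conditions: HF·pyridine, pyridine, THF, 0 °C → rt
Reagents that add atoms: none
Why: Fluoride cleavage of the silyl ether in a buffered acidic medium, chosen over a basic fluoride source so that the esters do not migrate.

Step 21
Reactants: 32 (1α,5β,6β,7α,8α,9β,10α)-1,6-diacetoxy-8-hydroxy-9-(hydroxymethyl)-5,8,9-trimethyl-4-methylidenedecalin-7-yl 2-methylpropanoate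
Product: 33 (1α,5β,6β,7α,8α,9β,10α)-1,6-diacetoxy-9-formyl-8-hydroxy-5,8,9-trimethyl-4-methylidenedecalin-7-yl 2-methylpropanoate
Conditions: Dess–Martin periodinane, CH2Cl2, rt
Reagents that add atoms: none
Why: Dess–Martin oxidation of the neopentyl primary alcohol; the tertiary alcohol cannot be oxidized, and the neutral medium avoids retro-aldol opening of the β-hydroxy aldehyde.

Step 22
Reactants: 34 2-[(trimethylsilyl)methyl]prop-2-en-1-ol; 35 prop-2-enoyl chloride
Product: 36 2-[(trimethylsilyl)methyl]prop-2-en-1-yl prop-2-enoate
Conditions: Et3N, CH2Cl2, 0 °C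
Reagents that add atoms: none
Why: Acylation of a primary alcohol with an acid chloride gives the allylsilane that carries C12, C13, C16 and the acrylate.

Step 23
Reactants: 33 (1α,5β,6β,7α,8α,9β,10α)-1,6-diacetoxy-9-formyl-8-hydroxy-5,8,9-trimethyl-4-methylidenedecalin-7-yl 2-methylpropanoate; 36 2-[(trimethylsilyl)methyl]prop-2-en-1-yl prop-2-enoate
Product: 37 (11R)-homoallylic alcohol: decalin of 33 with C9 bearing CH(OH)–CH2–C(=CH2)–CH2–O–CO–CH=CH2 (1α,6β-diacetate, 7α-isobutyrate, 8α-OH)
Conditions: Me2AlCl (3 equiv), CH2Cl2, −78 °C; 36; aq. sodium potassium tartrate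
Reagents that add atoms: none
Why: Hosomi–Sakurai allylation under chelation control: the aluminium alkoxide formed from the 8α-hydroxyl binds the aldehyde oxygen in a six-membered chelate (Cram chelate model), the face of the carbonyl toward C1 and its acetate is closed, and the allylsilane should attack anti to C10 from the C17/C20 side, which gives (11R). The esters and the methylene are not expected to react at −78 °C.

Step 24
Reactants: 37 (11R)-homoallylic alcohol
Product: 38 (11R)-acetate: decalin of 33 with C9 bearing CH(OAc)–CH2–C(=CH2)–CH2–O–CO–CH=CH2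
Conditions: Ac2O, pyridine, DMAP, CH2Cl2, rt
Reagents that add atoms: acetic anhydride, CC(=O)OC(C)=O
Why: Acetylation of the hindered secondary C11 hydroxyl with nucleophilic catalysis; the tertiary C8 hydroxyl stays free.

Step 25
Reactants: 38 (11R)-acetate
Product: 39 CNP0266716.2 (1α,6β,11R-triacetate, 7α-isobutyrate, 8α-ol, 4(18)-ene, 15,16-olide with C13=C14)
Conditions: second-generation Grubbs catalyst (5 mol%), CH2Cl2, 40 °C
Reagents that add atoms: none
Why: Ring-closing metathesis between the acrylate and the 1,1-disubstituted alkene forms the β-substituted butenolide with loss of ethene; the C4 methylene is flanked by a quaternary carbon and too far away to take part.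

## Compound list

1 | (3-bromopropoxy)(tert-butyl)dimethylsilane | CC(C)(C)[Si](C)(C)OCCCBr | starting material
2 | ethyl 2-methylbuta-2,3-dienoate | CCOC(=O)C(C)=C=C | starting material
3 | 3-(tert-butyldimethylsilyloxy)propylmagnesium bromide | CC(C)(C)[Si](C)(C)OCCC[Mg]Br | intermediate (not isolated)
4 | ethyl (±)-6-[(tert-butyldimethylsilyl)oxy]-2-methyl-3-methylidenehexanoate | CCOC(=O)C(C)C(=C)CCCO[Si](C)(C)C(C)(C)C | intermediate
5 | (±)-6-[(tert-butyldimethylsilyl)oxy]-2-methyl-3-methylidenehexanoic acid | OC(=O)C(C)C(=C)CCCO[Si](C)(C)C(C)(C)C | intermediate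
6 | 1-bromobut-2-yne | CC#CCBr | starting material
7 | dilithium dienediolate of 5 | [Li+].[Li+].[O-]C([O-])=C(C)C(=C)CCCO[Si](C)(C)C(C)(C)C | intermediate (not isolated)
8 | (2R)-2-(but-2-yn-1-yl)-6-[(tert-butyldimethylsilyl)oxy]-2-methyl-3-methylidenehexanoic acid | CC(C)(C)[Si](C)(C)OCCCC(=C)[C@](C)(C(=O)O)CC#CC | intermediate
9 | (3R,5Z)-3-{5-[(tert-butyldimethylsilyl)oxy]pent-1-en-2-yl}-5-ethylidene-3-methyloxolan-2-one | CC(C)(C)[Si](C)(C)OCCCC(=C)[C@](C)(C(=O)O1)C/C1=C/C | intermediate
10 | (2R)-2-{5-[(tert-butyldimethylsilyl)oxy]pent-1-en-2-yl}-2-methyl-4-oxohexanal | CC(C)(C)[Si](C)(C)OCCCC(=C)[C@](C)(C=O)CC(=O)CC | intermediate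
11 | ethyl 2-(triphenyl-λ5-phosphanylidene)propanoate | CCOC(=O)C(C)=P(c1ccccc1)(c1ccccc1)c1ccccc1 | starting material
12 | ethyl (2E,4S)-8-[(tert-butyldimethylsilyl)oxy]-2,4-dimethyl-5-methylidene-4-(2-oxobutyl)oct-2-enoate | CC(C)(C)[Si](C)(C)OCCCC(=C)[C@](C)(/C=C(\C)C(=O)OCC)CC(=O)CC | intermediate
13 | (2E,4S)-8-[(tert-butyldimethylsilyl)oxy]-4-(2-hydroxybutyl)-2,4-dimethyl-5-methylideneoct-2-en-1-ol (C7 epimers) | CC(C)(C)[Si](C)(C)OCCCC(=C)[C@](C)(/C=C(\C)CO)CC(O)CC | intermediate
14 | (5S,6E)-1-[(tert-butyldimethylsilyl)oxy]-5-(2-hydroxybutyl)-5,7-dimethyl-4-methylidene-8-[(triisopropylsilyl)oxy]oct-6-ene (C7 epimers) | CC(C)(C)[Si](C)(C)OCCCC(=C)[C@](C)(/C=C(\C)CO[Si](C(C)C)(C(C)C)C(C)C)CC(O)CC | intermediate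
15 | (5S,6E)-1-[(tert-butyldimethylsilyl)oxy]-5,7-dimethyl-4-methylidene-5-(2-oxobutyl)-8-[(triisopropylsilyl)oxy]oct-6-ene | CC(C)(C)[Si](C)(C)OCCCC(=C)[C@](C)(/C=C(\C)CO[Si](C(C)C)(C(C)C)C(C)C)CC(=O)CC | intermediate
16 | (5S,6E)-5,7-dimethyl-4-methylidene-5-(2-oxobutyl)-8-[(triisopropylsilyl)oxy]oct-6-en-1-ol | OCCCC(=C)[C@](C)(/C=C(\C)CO[Si](C(C)C)(C(C)C)C(C)C)CC(=O)CC | intermediate
17 | trimethylsilyl ether of 16 | C[Si](C)(C)OCCCC(=C)[C@](C)(/C=C(\C)CO[Si](C(C)C)(C(C)C)C(C)C)CC(=O)CC | intermediate (not isolated)
18 | trimethylsilyl ether of 19 | C[Si](C)(C)OCCCC(=C)[C@](C)(/C=C(\C)CO[Si](C(C)C)(C(C)C)C(C)C)C/C(O[Si](C)(C)C(C)(C)C)=C/C | intermediate (not isolated)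
19 | (5S,6E)-5-{(2Z)-2-[(tert-butyldimethylsilyl)oxy]but-2-en-1-yl}-5,7-dimethyl-4-methylidene-8-[(triisopropylsilyl)oxy]oct-6-en-1-ol | OCCCC(=C)[C@](C)(/C=C(\C)CO[Si](C(C)C)(C(C)C)C(C)C)C/C(O[Si](C)(C)C(C)(C)C)=C/C | intermediate
20 | (5S,6E)-5-{(2Z)-2-[(tert-butyldimethylsilyl)oxy]but-2-en-1-yl}-5,7-dimethyl-4-methylidene-8-[(triisopropylsilyl)oxy]oct-6-enal | O=CCCC(=C)[C@](C)(/C=C(\C)CO[Si](C(C)C)(C(C)C)C(C)C)C/C(O[Si](C)(C)C(C)(C)C)=C/C | intermediate
21 | (1α,5β,8β,9β,10α)-1-hydroxy-5,8,9-trimethyl-4-methylidene-9-{[(triisopropylsilyl)oxy]methyl}decalin-7-one | C=C1CC[C@H](O)[C@@H]2[C@]1(C)CC(=O)[C@H](C)[C@@]2(C)CO[Si](C(C)C)(C(C)C)C(C)C | intermediate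
22 | dipotassium C1 alkoxide, C6=C7 enolate of 21 | C=C1CC[C@H]([O-])[C@@H]2[C@]1(C)C=C([O-])[C@H](C)[C@@]2(C)CO[Si](C(C)C)(C(C)C)C(C)C.[K+].[K+] | intermediate (not isolated)
23 | (1α,5β,8β,9β,10α)-1,6-dihydroxy-5,8,9-trimethyl-4-methylidene-9-{[(triisopropylsilyl)oxy]methyl}decalin-7-one (C6 epimers) | C=C1CC[C@H](O)[C@@H]2[C@]1(C)C(O)C(=O)[C@H](C)[C@@]2(C)CO[Si](C(C)C)(C(C)C)C(C)C | intermediate
24 | (1α,5β,8β,9β,10α)-1-hydroxy-5,8,9-trimethyl-4-methylidene-9-{[(triisopropylsilyl)oxy]methyl}decalin-6,7-dione | C=C1CC[C@H](O)[C@@H]2[C@]1(C)C(=O)C(=O)[C@H](C)[C@@]2(C)CO[Si](C(C)C)(C(C)C)C(C)C | intermediate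
25 | dipotassium C1 alkoxide, C7=C8 enolate of 24 | C=C1CC[C@H]([O-])[C@@H]2[C@]1(C)C(=O)C([O-])=C(C)[C@@]2(C)CO[Si](C(C)C)(C(C)C)C(C)C.[K+].[K+] | intermediate (not isolated)
26 | (1α,5β,8α,9β,10α)-1,8-dihydroxy-5,8,9-trimethyl-4-methylidene-9-{[(triisopropylsilyl)oxy]methyl}decalin-6,7-dione | C=C1CC[C@H](O)[C@@H]2[C@]1(C)C(=O)C(=O)[C@@](C)(O)[C@@]2(C)CO[Si](C(C)C)(C(C)C)C(C)C | intermediate
27 | (1α,5β,6β,8α,9β,10α)-1,6,8-trihydroxy-5,8,9-trimethyl-4-methylidene-9-{[(triisopropylsilyl)oxy]methyl}decalin-7-one (present as its lithium alkoxide) | C=C1CC[C@H](O)[C@@H]2[C@]1(C)[C@H](O)C(=O)[C@@](C)(O)[C@@]2(C)CO[Si](C(C)C)(C(C)C)C(C)C | intermediate (not isolated)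
28 | (1α,5β,6β,7α,8α,9β,10α)-5,8,9-trimethyl-4-methylidene-9-{[(triisopropylsilyl)oxy]methyl}decalin-1,6,7,8-tetraol | C=C1CC[C@H](O)[C@@H]2[C@]1(C)[C@H](O)[C@@H](O)[C@@](C)(O)[C@@]2(C)CO[Si](C(C)C)(C(C)C)C(C)C | intermediate
29 | 7,8-O-dibutylstannylene acetal of 28 | C=C1CC[C@H](O)[C@@H]2[C@]1(C)[C@H](O)[C@H]3O[Sn](CCCC)(CCCC)O[C@@]3(C)[C@@]2(C)CO[Si](C(C)C)(C(C)C)C(C)C | intermediate (not isolated)
30 | 7-O-isobutyrate of 28 | C=C1CC[C@H](O)[C@@H]2[C@]1(C)[C@H](O)[C@@H](OC(=O)C(C)C)[C@@](C)(O)[C@@]2(C)CO[Si](C(C)C)(C(C)C)C(C)C | intermediate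
31 | 1,6-di-O-acetyl-7-O-isobutyryl derivative of 28 | C=C1CC[C@H](OC(C)=O)[C@@H]2[C@]1(C)[C@H](OC(C)=O)[C@@H](OC(=O)C(C)C)[C@@](C)(O)[C@@]2(C)CO[Si](C(C)C)(C(C)C)C(C)C | intermediate
32 | C11 alcohol: 31 without the silyl group | C=C1CC[C@H](OC(C)=O)[C@@H]2[C@]1(C)[C@H](OC(C)=O)[C@@H](OC(=O)C(C)C)[C@@](C)(O)[C@@]2(C)CO | intermediate
33 | C11 aldehyde | C=C1CC[C@H](OC(C)=O)[C@@H]2[C@]1(C)[C@H](OC(C)=O)[C@@H](OC(=O)C(C)C)[C@@](C)(O)[C@@]2(C)C=O | intermediate
34 | 2-[(trimethylsilyl)methyl]prop-2-en-1-ol | OCC(=C)C[Si](C)(C)C | starting material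
35 | prop-2-enoyl chloride | C=CC(Cl)=O | starting material
36 | 2-[(trimethylsilyl)methyl]prop-2-en-1-yl prop-2-enoate | C=CC(=O)OCC(=C)C[Si](C)(C)C | intermediate
37 | (11R)-homoallylic alcohol with acrylate | C=C1CC[C@H](OC(C)=O)[C@@H]2[C@]1(C)[C@H](OC(C)=O)[C@@H](OC(=O)C(C)C)[C@@](C)(O)[C@@]2(C)[C@@H](CC(=C)COC(=O)C=C)O | intermediate
38 | (11R)-acetate of 37 | C=C1CC[C@H](OC(C)=O)[C@@H]2[C@]1(C)[C@H](OC(C)=O)[C@@H](OC(=O)C(C)C)[C@@](C)(O)[C@@]2(C)[C@@H](CC(=C)COC(=O)C=C)OC(C)=O | intermediate
39 | CNP0266716.2 | C=C1CC[C@H](OC(C)=O)[C@@H]2[C@]1(C)[C@H](OC(C)=O)[C@@H](OC(=O)C(C)C)[C@@](C)(O)[C@@]2(C)[C@@H](CC1=CC(=O)OC1)OC(C)=O | target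

## Step count and least certain steps

Total step count: 25. Longest linear sequence: 24 steps (steps 1–21 and 23–25); step 22 is a one-step side branch.

**Step 13 (key step, Proposed new method).** The most likely failures are:
- loss of a proton from the C9 cation before C8 attacks (ene-type termination);
- attack of the C4 methylene on the activated aldehyde;
- closure of ring B through a boat, which gives the cis fusion;
- loss of the enol silane to the Lewis acid before the alkene has reacted.

Fallback (sets out from 16, returns at 21): the two rings are closed in separate steps of known type. Oxidation of 16 with Dess–Martin periodinane gives the keto aldehyde F1. SnCl4 in CH2Cl2 at −78 °C should bring about a chloride-terminated Prins closure of ring A and give the chloro alcohol F2. Silylation as in step 11 (TMSCl, then TBSOTf/Et3N) gives the silyl enol ether F3. ZnCl2 or TiCl4 then ionizes the tertiary chloride, so that the enol silane is tert-alkylated at C8 within the molecule, and methanolysis of the trimethylsilyl ether returns 21. The ring fusion is then no longer tied to one chair–chair array, so lower selectivity at C10 has to be expected.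

**Step 3.** Insufficient facial selectivity in the aggregate, or partial alkylation at the γ-carbon, would lower the enantiomeric purity of the only stereocentre from which all others derive.

Fallback (sets out from 4, returns at 8): deprotonation of 4 with LiN(i-Pr)2 and alkylation with 6 gives the racemic quaternary ester F4. Saponification (KOH, aq. EtOH, heat) gives the racemic acid F5. Crystallization with 1-phenylethylamine of the appropriate handedness gives the diastereomerically pure ammonium salt F6, from which acid liberates 8.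

**Step 17.** Reductive loss of the C6 or C8 oxygen from the ketyl, or protonation of the enediolate at C7 instead of C6, would give deoxygenated material or the wrong diol.

Fallback (sets out from 26, returns at 28): NaBH4 in MeOH reduces both carbonyl groups from the open α-face to the 7β-epimeric tetraol F7. Ru(CO)2Cl(C5Ph5) with KOt-Bu in toluene then equilibrates the secondary carbinols by reversible dehydrogenation. Since 28 has all three secondary hydroxyls equatorial, it is the thermodynamic end point.

**Step 23.** Poor facial selectivity at the aldehyde is possible if the chelate does not form, for example through competition of the ester carbonyls for aluminium. The C11 epimers would then form together.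

Fallback (sets out from 37 as the mixture of C11 epimers, returns at 37): oxidation with Dess–Martin periodinane gives the C11 ketone F8. Corey–Bakshi–Shibata reduction with the (S)-oxazaborolidine and catecholborane at −78 °C, in which the quaternary C9 is the large and C12 the small substituent, should then give the (11R)-alcohol under reagent control.

## Further compounds

F1 | step 13 | (2E... keto aldehyde) (5S,6E)-5,7-dimethyl-4-methylidene-5-(2-oxobutyl)-8-[(triisopropylsilyl)oxy]oct-6-enal | O=CCCC(=C)[C@](C)(/C=C(\C)CO[Si](C(C)C)(C(C)C)C(C)C)CC(=O)CC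
F2 | step 13 | chloro alcohol: ring A with 1α-OH, 4-methylene, C5 bearing methyl and 2-oxobutyl, C10 bearing 2-chloro-1-[(triisopropylsilyl)oxy]propan-2-yl | C=C1CC[C@H](O)[C@H]([C@]1(C)CC(=O)CC)C(C)(Cl)CO[Si](C(C)C)(C(C)C)C(C)C
F3 | step 13 | silyl enol ether: F2 as its C1 trimethylsilyl ether and (Z)-C7 tert-butyldimethylsilyl enol ether | C=C1CC[C@H](O[Si](C)(C)C)[C@H]([C@]1(C)C/C(O[Si](C)(C)C(C)(C)C)=C/C)C(C)(Cl)CO[Si](C(C)C)(C(C)C)C(C)C
F4 | step 3 | ethyl (±)-2-(but-2-yn-1-yl)-6-[(tert-butyldimethylsilyl)oxy]-2-methyl-3-methylidenehexanoate | CCOC(=O)C(C)(CC#CC)C(=C)CCCO[Si](C)(C)C(C)(C)C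
F5 | step 3 | (±)-2-(but-2-yn-1-yl)-6-[(tert-butyldimethylsilyl)oxy]-2-methyl-3-methylidenehexanoic acid | OC(=O)C(C)(CC#CC)C(=C)CCCO[Si](C)(C)C(C)(C)C
F6 | step 3 | 1-phenylethylammonium salt of 8 (hand of the amine not drawn) | CC(C)(C)[Si](C)(C)OCCCC(=C)[C@](C)(C(=O)[O-])CC#CC.CC([NH3+])c1ccccc1
F7 | step 17 | (1α,5β,6β,7β,8α,9β,10α)-tetraol, the C7 epimer of 28 | C=C1CC[C@H](O)[C@@H]2[C@]1(C)[C@H](O)[C@H](O)[C@@](C)(O)[C@@]2(C)CO[Si](C(C)C)(C(C)C)C(C)C
F8 | step 23 | C11 ketone of 37 | C=C1CC[C@H](OC(C)=O)[C@@H]2[C@]1(C)[C@H](OC(C)=O)[C@@H](OC(=O)C(C)C)[C@@](C)(O)[C@@]2(C)C(=O)CC(=C)COC(=O)C=C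
A1 | alternative 1 | trans-decalin-1,8-dione with C4 dimethyl ketal, C5 and C9 methyls and C9 nitrile | COC1(OC)CCC(=O)[C@@H]2[C@]1(C)CCC(=O)[C@@]2(C)C#N
A2 | alternative 2 | isoxazoline-fused decalin with furylmethyl side chain, C4 dioxolane, C1 and C6 silyl ethers, C7 alcohol | C12(OCCO1)CC[C@H](O[Si](C)(C)C(C)(C)C)[C@@H]3[C@]2(C)[C@H](O[Si](C)(C)C(C)(C)C)[C@@H](O)[C@@]4(C)ON=C(Cc5ccoc5)[C@@]34C
A3 | alternative 3 | decalin cis-7,8-diol with C4 methylene, C1 and C6 silyl ethers and C11 p-methoxybenzyl ether | C=C1CC[C@H](O[Si](C)(C)C(C)(C)C)[C@@H]2[C@]1(C)[C@H](O[Si](C)(C)C(C)(C)C)[C@@H](O)[C@@](C)(O)[C@@]2(C)COCc3ccc(OC)cc3
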